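**Plan**
- Retrosynthetic cuts, in order: (a) in the butenolide, the bond from the α-CH to the carbonyl carbon and the bond from the ring oxygen to the CH2, which takes out one CO2 and leaves a 2-(trienyl)allyl bromide; (b) the C–C bond between that allyl unit and the diene, and the neighbouring CH=CH; (c) the exocyclic (Z)-C=C and the ring C–O of the γ-lactone; (d) the C–C bond between a phosphonoacetate and a chloro enone.
- Forward order: phosphonate 7 (steps 1–4) and aldehyde 11 from farnesyl acetate (steps 5–7) are joined to the Z-enoate; ring A (γ-lactone) closes first; the chain is extended at its far end to the triene; ring B (butenolide) closes last.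
- Stereochemistry: the single (R) centre comes from a CBS reduction (catalyst control); the Z-alkylidene from a Still–Gennari olefination; the two trisubstituted E-alkenes from farnesyl acetate; the E,E-diene from the E-enal, an E-selective Takai–Utimoto olefination and a stereoretentive coupling.
- Feature used by the key step: in ring B the C(=O)–O unit is one molecule of CO2, and the other three ring atoms (α-CH, β-carbon carrying the trienyl chain, O–CH2) form a 2-substituted allyl unit. In the precursor both ends of this unit are CH2, so no alkene geometry has to be set; a sulfonium group makes one end a carbon nucleophile for the carbon of CO2 and then leaves when the oxygen of CO2 closes the ring.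

Key step: step 14

Assumption: in the CBS reduction of 5 the alkenyl group acts as the large substituent, as it does for simple enones, so the (S)-catalyst should give the (4R)-alcohol; compounds 1, 2, 4, 8, 16, 18 and 21 are bought.

**Route**

Step 1
Reactants: 1 2-chloro-N-methoxy-N-methylacetamide; 2 (2-methylprop-1-en-1-yl)magnesium bromide
Product: 3 1-chloro-4-methylpent-3-en-2-one
Conditions: THF, −78 → 0 °C; aq. NH4Cl
Reagents that add atoms: none
Why: Weinreb ketone synthesis: the chelated tetrahedral magnesium adduct survives until work-up, so the Grignard reagent adds only once and the α-chloride is not touched.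

Step 2
Reactants: 3 1-chloro-4-methylpent-3-en-2-one; 4 methyl 2-[bis(2,2,2-trifluoroethoxy)phosphoryl]acetate
Product: 5 methyl 2-[bis(2,2,2-trifluoroethoxy)phosphoryl]-6-methyl-4-oxohept-5-enoate (racemic)
Conditions: NaH, THF, 0 °C → rt (4 in slight excess)
Reagents that add atoms: none
Why: SN2 alkylation of the sodium phosphonoacetate carbanion by an α-chloro ketone, a highly activated primary electrophile; C2 forms as a mixture of epimers, which does not matter because this centre becomes sp2 in step 8.

Step 3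
Reactants: 5 methyl 2-[bis(2,2,2-trifluoroethoxy)phosphoryl]-6-methyl-4-oxohept-5-enoate
Product: 6 methyl (4R)-2-[bis(2,2,2-trifluoroethoxy)phosphoryl]-4-hydroxy-6-methylhept-5-enoate (both C2 epimers)
Conditions: (S)-2-methyl-CBS-oxazaborolidine (20 mol %), BH3·SMe2, toluene/THF, −40 °C; MeOH
Reagents that add atoms: none
Why: Corey–Bakshi–Shibata reduction: the ketone should bind the catalyst–borane complex with the bulkier β,β-disubstituted alkenyl group turned away from the B-methyl group, and intramolecular hydride delivery under catalyst control then sets the (4R)-carbinol, while ester and phosphonate are not reduced at −40 °C.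

Step 4
Reactants: 6 methyl (4R)-2-[bis(2,2,2-trifluoroethoxy)phosphoryl]-4-hydroxy-6-methylhept-5-enoate
Product: 7 methyl (4R)-2-[bis(2,2,2-trifluoroethoxy)phosphoryl]-4-[(tert-butyldimethylsilyl)oxy]-6-methylhept-5-enoate (both C2 epimers)
Conditions: TBSOTf, 2,6-lutidine, CH2Cl2, −78 °C
Reagents that add atoms: tert-butyldimethylsilyl trifluoromethanesulfonate (TBSOTf), CC(C)(C)[Si](C)(C)OS(=O)(=O)C(F)(F)F
Why: O-silylation with the reactive silyl triflate at −78 °C should outrun lactonisation of the γ-hydroxy ester; the stereocentre is not involved.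

Step 5
Reactants: 8 (2E,6E)-3,7,11-trimethyldodeca-2,6,10-trien-1-yl acetate ((E,E)-farnesyl acetate)
Product: 9 (2E,6E)-10-bromo-11-hydroxy-3,7,11-trimethyldodeca-2,6-dien-1-yl acetate (racemic)
Conditions: NBS, THF/H2O, 0 °C
Reagents that add atoms: N-bromosuccinimide, O=C1CCC(=O)N1Br; water, O
Why: Bromohydrin formation (Markovnikov opening of the bromonium ion by water): the terminal trisubstituted alkene is the most accessible and electron-rich, and the 2,3-alkene is deactivated by the allylic acetate; the new racemic centre is removed in step 7.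

Step 6
Reactants: 9 (2E,6E)-10-bromo-11-hydroxy-3,7,11-trimethyldodeca-2,6-dien-1-yl acetate
Product: 10 (2E,6E)-9-(3,3-dimethyloxiran-2-yl)-3,7-dimethylnona-2,6-dien-1-ol (racemic)
Conditions: K2CO3, MeOH, rt
Reagents that add atoms: none
Why: Intramolecular Williamson closure of the bromohydrin to the epoxide, with methanolysis of the acetate in the same medium.

Step 7
Reactants: 10 (2E,6E)-9-(3,3-dimethyloxiran-2-yl)-3,7-dimethylnona-2,6-dien-1-ol
Product: 11 (4E,8E)-10-hydroxy-4,8-dimethyldeca-4,8-dienal
Conditions: HIO4·2H2O, THF/H2O, 0 °C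
Reagents that add atoms: none
Why: Periodic acid opens the epoxide to the vicinal diol (water attacks the tertiary carbon) and cleaves it by glycol cleavage to the aldehyde and acetone, without touching the alkenes or the allylic alcohol.

Step 8
Reactants: 7 methyl (4R)-2-[bis(2,2,2-trifluoroethoxy)phosphoryl]-4-[(tert-butyldimethylsilyl)oxy]-6-methylhept-5-enoate; 11 (4E,8E)-10-hydroxy-4,8-dimethyldeca-4,8-dienal
Product: 12 methyl (2Z,6E,10E)-2-[(2R)-2-[(tert-butyldimethylsilyl)oxy]-4-methylpent-3-en-1-yl]-12-hydroxy-6,10-dimethyldodeca-2,6,10-trienoate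
Conditions: KN(SiMe3)2 (slightly less than 7), 18-crown-6, THF, −78 °C; then 11
Reagents that add atoms: none
Why: Still–Gennari olefination: the electron-poor bis(trifluoroethyl) phosphonate with a crown-separated potassium ion eliminates fast from the kinetically formed adduct, which should give the (Z)-trisubstituted enoate (ester cis to the chain); the free primary hydroxyl is far less acidic than the phosphonate and is tolerated.

Step 9
Reactants: 12 methyl (2Z,6E,10E)-2-[(2R)-2-[(tert-butyldimethylsilyl)oxy]-4-methylpent-3-en-1-yl]-12-hydroxy-6,10-dimethyldodeca-2,6,10-trienoate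
Product: 14 (3Z,5R)-3-[(4E,8E)-10-hydroxy-4,8-dimethyldeca-4,8-dien-1-ylidene]-5-(2-methylprop-1-en-1-yl)oxolan-2-one, via dihydroxy ester 13 (not isolated)
Conditions: HF·pyridine, pyridine, THF, 0 °C → rt; then PPTS (cat.), CH2Cl2, rt
Reagents that add atoms: none
Why: Fluoride cleavage of the silyl ether followed by 5-exo-trig lactonisation of the γ-hydroxy ester closes ring A; the C–O bond at the stereocentre is not broken, so (R) is retained, and the Z-alkene is not affected.

Step 10
Reactants: 14 (3Z,5R)-3-[(4E,8E)-10-hydroxy-4,8-dimethyldeca-4,8-dien-1-ylidene]-5-(2-methylprop-1-en-1-yl)oxolan-2-one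
Product: 15 (2E,6E,10Z)-3,7-dimethyl-10-[(5R)-5-(2-methylprop-1-en-1-yl)-2-oxooxolan-3-ylidene]deca-2,6-dienal
Conditions: MnO2, CH2Cl2, rt
Reagents that add atoms: none
Why: Chemoselective MnO2 oxidation of the only remaining allylic alcohol to the (E)-enal.

Step 11
Reactants: 15 (2E,6E,10Z)-3,7-dimethyl-10-[(5R)-5-(2-methylprop-1-en-1-yl)-2-oxooxolan-3-ylidene]deca-2,6-dienal; 16 2-(dichloromethyl)-4,4,5,5-tetramethyl-1,3,2-dioxaborolane
Product: 17 (3Z,5R)-3-[(4E,8E,10E)-4,8-dimethyl-11-(4,4,5,5-tetramethyl-1,3,2-dioxaborolan-2-yl)undeca-4,8,10-trien-1-ylidene]-5-(2-methylprop-1-en-1-yl)oxolan-2-one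
Conditions: CrCl2, LiI, THF, rt
Reagents that add atoms: none
Why: Takai–Utimoto boryl olefination: the gem-dichromium reagent formed from 16 adds to the aldehyde and eliminates to the (E)-alkenyl boronate; lactones and isolated alkenes are inert to CrCl2.

Step 12
Reactants: 17 (3Z,5R)-3-[(4E,8E,10E)-4,8-dimethyl-11-(4,4,5,5-tetramethyl-1,3,2-dioxaborolan-2-yl)undeca-4,8,10-trien-1-ylidene]-5-(2-methylprop-1-en-1-yl)oxolan-2-one; 18 2-bromoprop-2-en-1-ol
Product: 19 (3Z,5R)-3-[(4E,8E,10E)-12-(hydroxymethyl)-4,8-dimethyltrideca-4,8,10,12-tetraen-1-ylidene]-5-(2-methylprop-1-en-1-yl)oxolan-2-one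
Conditions: Pd(dppf)Cl2 (5 mol %), K3PO4 (aq.), THF, 40 °C
Reagents that add atoms: none
Why: Suzuki–Miyaura coupling of the alkenyl boronate with the vinyl bromide, with retention of the diene geometry; the free hydroxyl and the lactone should tolerate the mild phosphate base.

Step 13
Reactants: 19 (3Z,5R)-3-[(4E,8E,10E)-12-(hydroxymethyl)-4,8-dimethyltrideca-4,8,10,12-tetraen-1-ylidene]-5-(2-methylprop-1-en-1-yl)oxolan-2-one
Product: 20 (3Z,5R)-3-[(4E,8E,10E)-12-(bromomethyl)-4,8-dimethyltrideca-4,8,10,12-tetraen-1-ylidene]-5-(2-methylprop-1-en-1-yl)oxolan-2-one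
Conditions: CBr4, PPh3, CH2Cl2, −20 °C; used at once
Reagents that add atoms: carbon tetrabromide, BrC(Br)(Br)Br
Why: Appel bromination of the primary allylic alcohol at low temperature; SN2 and SN2′ attack give the same bromide because both ends of the allyl unit are CH2.

Step 14
Reactants: 20 (3Z,5R)-3-[(4E,8E,10E)-12-(bromomethyl)-4,8-dimethyltrideca-4,8,10,12-tetraen-1-ylidene]-5-(2-methylprop-1-en-1-yl)oxolan-2-one; 21 carbon dioxide
Product: 24 (3Z,5R)-3-[(4E,8E,10E)-4,8-dimethyl-11-(5-oxo-2,5-dihydrofuran-3-yl)undeca-4,8,10-trien-1-ylidene]-5-(2-methylprop-1-en-1-yl)oxolan-2-one, via sulfonium bromide 22 (not isolated), via carboxylate betaine 23 (not isolated)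
Conditions: tetrahydrothiophene (1.5 equiv), MeCN, rt; this solution added slowly to Cs2CO3 (2 equiv), CO2 (1 atm), MeCN (high dilution), 0 → 40 °C
Reagents that add atoms: none
Why: Proposed new method: tetrahydrothiophene S-alkylates the allylic bromide to sulfonium salt 22; Cs2CO3 deprotonates its S-CH2 to the semi-stabilised allyl ylide, whose carbon adds to CO2 to give betaine 23, and the carboxylate oxygen then expels the neutral sulfide from the allyl unit, either directly at the far CH2 with allylic shift (SN2′) or, after 1,3-prototropy to the (Z)-4-sulfonio-2-enoate, by SN2, both leading to the same butenolide. The closest known reaction types are the C-carboxylation of phosphorus ylides by CO2 to phosphonium carboxylate betaines, the formal [3+2] annulations of allylic phosphonium and sulfonium ylides in which the onium group leaves in the ring-closing step, alkyl transfer from sulfonium salts to carboxylates, and the palladium-catalysed [3+2] cycloaddition of trimethylenemethane with CO2 to butenolides. Ring B closes by O-alkylation of the carboxylate, as 5-endo-trig SN2′ (the geometry of the known 5-endo halolactonisation of but-3-enoic acids, since the tether carbon bearing sulfur is sp3) or as 5-exo-tet SN2; no stereocentre is formed. The step needs C-carboxylation and intramolecular closure to win over protonation of the ylide at its far carbon, the [2,3]-shift of a ring ylide and intermolecular O-alkylation; because both ends of the 2-substituted allyl unit are CH2, neither the site of carboxylation nor an alkene geometry matters, ylide formation, carboxylation and prototropy are reversible whereas loss of the sulfide is not, and slow addition at high dilution under CO2 keeps the sulfonium salt scarce. The carbonate base is too weak to enolise ring A, so the Z-alkylidene lactone, the stereocentre and the E,E-diene should be carried through unchanged.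

**Compound list**

1 | 2-chloro-N-methoxy-N-methylacetamide | CON(C)C(=O)CCl | starting material
2 | (2-methylprop-1-en-1-yl)magnesium bromide | CC(C)=C[Mg]Br | starting material
3 | 1-chloro-4-methylpent-3-en-2-one | CC(C)=CC(=O)CCl | intermediate
4 | methyl 2-[bis(2,2,2-trifluoroethoxy)phosphoryl]acetate | COC(=O)CP(=O)(OCC(F)(F)F)OCC(F)(F)F | starting material
5 | methyl 2-[bis(2,2,2-trifluoroethoxy)phosphoryl]-6-methyl-4-oxohept-5-enoate (racemic) | COC(=O)C(CC(=O)C=C(C)C)P(=O)(OCC(F)(F)F)OCC(F)(F)F | intermediate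
6 | methyl (4R)-2-[bis(2,2,2-trifluoroethoxy)phosphoryl]-4-hydroxy-6-methylhept-5-enoate (both C2 epimers) | CC(C)=C[C@H](O)CC(C(=O)OC)P(=O)(OCC(F)(F)F)OCC(F)(F)F | intermediate
7 | methyl (4R)-2-[bis(2,2,2-trifluoroethoxy)phosphoryl]-4-[(tert-butyldimethylsilyl)oxy]-6-methylhept-5-enoate (both C2 epimers) | CC(C)=C[C@H](O[Si](C)(C)C(C)(C)C)CC(C(=O)OC)P(=O)(OCC(F)(F)F)OCC(F)(F)F | intermediate
8 | (2E,6E)-3,7,11-trimethyldodeca-2,6,10-trien-1-yl acetate ((E,E)-farnesyl acetate) | CC(C)=CCC/C(C)=C/CC/C(C)=C/COC(C)=O | starting material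
9 | (2E,6E)-10-bromo-11-hydroxy-3,7,11-trimethyldodeca-2,6-dien-1-yl acetate (racemic) | CC(C)(O)C(Br)CC/C(C)=C/CC/C(C)=C/COC(C)=O | intermediate
10 | (2E,6E)-9-(3,3-dimethyloxiran-2-yl)-3,7-dimethylnona-2,6-dien-1-ol (racemic) | CC1(C)OC1CC/C(C)=C/CC/C(C)=C/CO | intermediate
11 | (4E,8E)-10-hydroxy-4,8-dimethyldeca-4,8-dienal | O=CCC/C(C)=C/CC/C(C)=C/CO | intermediate
12 | methyl (2Z,6E,10E)-2-[(2R)-2-[(tert-butyldimethylsilyl)oxy]-4-methylpent-3-en-1-yl]-12-hydroxy-6,10-dimethyldodeca-2,6,10-trienoate | CC(C)=C[C@H](O[Si](C)(C)C(C)(C)C)C/C(=C/CC/C(C)=C/CC/C(C)=C/CO)C(=O)OC | intermediate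
13 | methyl (2Z,6E,10E)-12-hydroxy-2-[(2R)-2-hydroxy-4-methylpent-3-en-1-yl]-6,10-dimethyldodeca-2,6,10-trienoate | CC(C)=C[C@H](O)C/C(=C/CC/C(C)=C/CC/C(C)=C/CO)C(=O)OC | intermediate (not isolated)
14 | (3Z,5R)-3-[(4E,8E)-10-hydroxy-4,8-dimethyldeca-4,8-dien-1-ylidene]-5-(2-methylprop-1-en-1-yl)oxolan-2-one | CC(C)=C[C@H]1C/C(=C/CC/C(C)=C/CC/C(C)=C/CO)C(=O)O1 | intermediate
15 | (2E,6E,10Z)-3,7-dimethyl-10-[(5R)-5-(2-methylprop-1-en-1-yl)-2-oxooxolan-3-ylidene]deca-2,6-dienal | CC(C)=C[C@H]1C/C(=C/CC/C(C)=C/CC/C(C)=C/C=O)C(=O)O1 | intermediate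
16 | 2-(dichloromethyl)-4,4,5,5-tetramethyl-1,3,2-dioxaborolane | ClC(Cl)B1OC(C)(C)C(C)(C)O1 | starting material
17 | (3Z,5R)-3-[(4E,8E,10E)-4,8-dimethyl-11-(4,4,5,5-tetramethyl-1,3,2-dioxaborolan-2-yl)undeca-4,8,10-trien-1-ylidene]-5-(2-methylprop-1-en-1-yl)oxolan-2-one | CC(C)=C[C@H]1C/C(=C/CC/C(C)=C/CC/C(C)=C/C=C/B2OC(C)(C)C(C)(C)O2)C(=O)O1 | intermediate
18 | 2-bromoprop-2-en-1-ol | OCC(Br)=C | starting material
19 | (3Z,5R)-3-[(4E,8E,10E)-12-(hydroxymethyl)-4,8-dimethyltrideca-4,8,10,12-tetraen-1-ylidene]-5-(2-methylprop-1-en-1-yl)oxolan-2-one | CC(C)=C[C@H]1C/C(=C/CC/C(C)=C/CC/C(C)=C/C=C/C(=C)CO)C(=O)O1 | intermediate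
20 | (3Z,5R)-3-[(4E,8E,10E)-12-(bromomethyl)-4,8-dimethyltrideca-4,8,10,12-tetraen-1-ylidene]-5-(2-methylprop-1-en-1-yl)oxolan-2-one | CC(C)=C[C@H]1C/C(=C/CC/C(C)=C/CC/C(C)=C/C=C/C(=C)CBr)C(=O)O1 | intermediate
21 | carbon dioxide | O=C=O | starting material
22 | 1-[(3E,5E,9E,13Z)-6,10-dimethyl-2-methylidene-13-[(5R)-5-(2-methylprop-1-en-1-yl)-2-oxooxolan-3-ylidene]trideca-3,5,9-trien-1-yl]thiolan-1-ium bromide | CC(C)=C[C@H]1C/C(=C/CC/C(C)=C/CC/C(C)=C/C=C/C(=C)C[S+]2CCCC2)C(=O)O1.[Br-] | intermediate (not isolated)
23 | (4E,6E,10E,14Z)-7,11-dimethyl-3-methylidene-14-[(5R)-5-(2-methylprop-1-en-1-yl)-2-oxooxolan-3-ylidene]-2-(thiolan-1-ium-1-yl)tetradeca-4,6,10-trienoate (zwitterion, both C2 epimers) | CC(C)=C[C@H]1C/C(=C/CC/C(C)=C/CC/C(C)=C/C=C/C(=C)C([S+]2CCCC2)C([O-])=O)C(=O)O1 | intermediate (not isolated)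
24 | (3Z,5R)-3-[(4E,8E,10E)-4,8-dimethyl-11-(5-oxo-2,5-dihydrofuran-3-yl)undeca-4,8,10-trien-1-ylidene]-5-(2-methylprop-1-en-1-yl)oxolan-2-one | CC(C)=C[C@H]1C/C(=C/CC/C(C)=C/CC/C(C)=C/C=C/C2=CC(=O)OC2)C(=O)O1 | target

**Count**

Total steps: 14. Longest linear sequence: 11 steps (steps 1–4 and 8–14, from 1 to 24); the farnesyl branch (steps 5–7) joins at step 8.

**Steps most likely to fail**

Step 14 (proposed new method). What may go wrong: the ylide may be protonated at its far carbon to a vinylsulfonium salt that is consumed by conjugate addition, or carboxylate and carbonate may alkylate intermolecularly, so that ring closure with loss of the sulfide is outrun. The fallback uses known chemistry; it sets out from 17 and comes back at 24. Suzuki–Miyaura coupling of dienyl boronate 17 with commercial 4-bromofuran-2(5H)-one (BrC1=CC(=O)OC1; Pd(PPh3)4, K3PO4, THF/H2O, rt) joins a finished ring B to the diene with retention of the E geometry and should give 24 directly. Steps 12 to 14 are then not needed and no new compound is made (F0).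

Step 3. What may go wrong: poor facial selectivity, because the small substituent of ketone 5 is a branched CH2 group carrying phosphonate and ester, and the phosphoryl oxygen may bind boron. The fallback sets out from 3 and comes back at 7. Chloro ketone 3, whose small substituent is a plain CH2Cl, is reduced first with the same CBS system to (2S)-1-chloro-4-methylpent-3-en-2-ol F1. This is silylated (TBSCl, imidazole, DMF) to tert-butyl{[(2S)-1-chloro-4-methylpent-3-en-2-yl]oxy}dimethylsilane F2 and converted by Finkelstein exchange (NaI, butan-2-one, reflux) into tert-butyl{[(2S)-1-iodo-4-methylpent-3-en-2-yl]oxy}dimethylsilane F3. Alkylation of the sodium salt of 4 with F3 (NaH, DMSO, 50 °C) should then give 7, so the stereocentre is set before the C–C bond is made.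

Step 12. What may go wrong: protodeboronation of the dienyl boronate, or hydrolysis and Z-to-E isomerisation of the alkylidene lactone of ring A in the basic aqueous medium. The fallback sets out from 15 and comes back at 19. Takai iodo-olefination of enal 15 (CHI3, CrCl2, THF/dioxane) should give (3Z,5R)-3-[(4E,8E,10E)-11-iodo-4,8-dimethylundeca-4,8,10-trien-1-ylidene]-5-(2-methylprop-1-en-1-yl)oxolan-2-one F4. A Stille coupling of F4 with 2-(tributylstannyl)prop-2-en-1-ol (C=C(CO)[Sn](CCCC)(CCCC)CCCC; Pd2(dba)3, AsPh3, NMP, rt) under neutral, base-free conditions should then give 19.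

**Further compounds**

F0 | step 14 | none | none
F1 | step 3 | (2S)-1-chloro-4-methylpent-3-en-2-ol | CC(C)=C[C@H](O)CCl
F2 | step 3 | tert-butyl{[(2S)-1-chloro-4-methylpent-3-en-2-yl]oxy}dimethylsilane | CC(C)=C[C@H](O[Si](C)(C)C(C)(C)C)CCl
F3 | step 3 | tert-butyl{[(2S)-1-iodo-4-methylpent-3-en-2-yl]oxy}dimethylsilane | CC(C)=C[C@H](O[Si](C)(C)C(C)(C)C)CI
F4 | step 12 | (3Z,5R)-3-[(4E,8E,10E)-11-iodo-4,8-dimethylundeca-4,8,10-trien-1-ylidene]-5-(2-methylprop-1-en-1-yl)oxolan-2-one | CC(C)=C[C@H]1C/C(=C/CC/C(C)=C/CC/C(C)=C/C=C/I)C(=O)O1
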